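**Strategy.** The tetramer is cut at its three C4–C8 interflavan bonds. The lower epicatechin–epicatechin–catechin trimer is assembled from the natural monomers, while ring C of the top unit is built de novo. The key step is a magnesium-templated (3+3) annulation of 3,5-bis(benzyloxy)phenol with an enantiopure cis-3-aryl-2,3-epoxy aldehyde: the ortho carbon of the phenoxide adds to the aldehyde (C4a–C4) and its oxygen opens the epoxide at the benzylic carbon with inversion (O1–C2). It exploits ring A as a 1,3-C,O-binucleophile and C2 and C4 of ring C as 1,3-related electrophilic benzylic carbons, and delivers a 2,3-cis-flavan-3,4-diol whose C4 hydroxyl is the leaving group for the last 4β→8 coupling.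

Key step: step 4

Assumption: compounds 1, 2, 6, 10 and 13 are bought; diol 9 is carried as a mixture of C4 epimers (its C4 is written without a descriptor) because both epimers ionise to the same C4 cation in step 10.

**Route**

Step 1
Reactants: 1 3,4-bis(benzyloxy)benzaldehyde; 2 ethyl 2-(diphenoxyphosphoryl)acetate
Product: 3 ethyl (Z)-3-[3,4-bis(benzyloxy)phenyl]prop-2-enoate
Conditions: NaH, THF, −78 → 0 °C
Reagents that add atoms: none
Why: Ando variant of the Horner–Wadsworth–Emmons olefination, in which the electron-poor diphenyl phosphonate eliminates fast from the kinetically formed adduct and should give the Z-cinnamate from an aromatic aldehyde.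

Step 2
Reactants: 3 ethyl (Z)-3-[3,4-bis(benzyloxy)phenyl]prop-2-enoate
Product: 4 ethyl (2S,3S)-3-[3,4-bis(benzyloxy)phenyl]oxirane-2-carboxylate (cis-glycidate)
Conditions: (S,S)-N,N'-bis(3,5-di-tert-butylsalicylidene)-1,2-cyclohexanediaminomanganese chloride, (salen)MnCl, trivalent manganese (5 mol %), 4-phenylpyridine N-oxide, aqueous NaOCl (pH 11.3), CH2Cl2, 0–4 °C
Reagents that add atoms: sodium hypochlorite, [Na+].[O-]Cl
Why: Jacobsen–Katsuki epoxidation, for which cis-cinnamate esters are a favoured substrate class; the (S,S)-salen ligand should set both epoxide carbons as (2S,3S) (the (R,R) catalyst gives the (2R,3R) cis-glycidate), and the N-oxide additive limits stepwise collapse to the trans-epoxide.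

Step 3
Reactants: 4 ethyl (2S,3S)-3-[3,4-bis(benzyloxy)phenyl]oxirane-2-carboxylate
Product: 5 (2S,3S)-3-[3,4-bis(benzyloxy)phenyl]oxirane-2-carbaldehyde (cis-epoxy aldehyde)
Conditions: i-Bu2AlH (1.05 equiv), CH2Cl2, −78 °C; aqueous potassium sodium tartrate (KNaC4H4O6) work-up; used crude
Reagents that add atoms: none
Why: partial ester reduction through the aluminium hemiacetal that is stable at −78 °C, which should leave the epoxide and both of its stereocentres untouched because the oxiranyl α-hydrogen does not enolise.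

Step 4
Reactants: 5 (2S,3S)-3-[3,4-bis(benzyloxy)phenyl]oxirane-2-carbaldehyde; 6 3,5-bis(benzyloxy)phenol
Product: 9 5,7,3',4'-tetra-O-benzyl-(2R,3R)-2,3-cis-flavan-3,4-diol (C4 epimers), via magnesium phenoxide 7 (not isolated), via epoxy carbinol 8 (not isolated)
Conditions: Bu2Mg (0.5 equiv), toluene, 0 °C; then 5, 0 °C → rt; H2O quench
Reagents that add atoms: none
Why: Proposed new method: magnesium phenoxide 7 binds the aldehyde oxygen of 5 and delivers its ortho carbon to the carbonyl through a six-membered chelate (C4a–C4, giving 8 as its magnesium salt), and the same metal-bound phenoxide oxygen then opens the magnesium-activated cis-epoxide at its benzylic carbon (O1–C2). The closest known reaction types are the ortho-specific hydroxyalkylation of magnesium phenoxides by aldehydes and the phenol-to-aryl-epoxide cyclisation used to close ring C of flavan-3-ols; their union as one annulation on an epoxy aldehyde is the untested part. Ring C closes by 6-endo opening of the epoxide, preferred over 5-exo attack at C3 because the electron-rich ring B stabilises positive charge at the benzylic carbon. C2 is set by SN2 inversion at that carbon, so the (2S,3S)-cis-epoxide gives the 2,3-cis (2R,3R) pattern, C3 is carried over from the epoxide unchanged, and C4 forms without control, which is harmless because it is ionised in step 10. The step needs ortho-C attack over para-C and O-alkylation, secured by the chelate in non-coordinating toluene, and invertive over ionising epoxide opening, secured by halide-free aprotic conditions free of Brønsted acid.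

Step 5
Reactants: 10 (−)-epicatechin
Product: 11 5,7,3',4'-tetra-O-benzyl-(−)-epicatechin
Conditions: BnBr (4.2 equiv), K2CO3, DMF, 0 °C → rt
Reagents that add atoms: benzyl bromide, BrCc1ccccc1
Why: Williamson etherification in which carbonate deprotonates only the four phenols, so the secondary 3-OH should stay free and no stereocentre is touched at this temperature.

Step 6
Reactants: 11 5,7,3',4'-tetra-O-benzyl-(−)-epicatechin
Product: 12 5,7,3',4'-tetra-O-benzyl-4β-(2-ethoxyethoxy)-(−)-epicatechin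
Conditions: DDQ, 2-ethoxyethanol, CH2Cl2, rt
Reagents that add atoms: 2-ethoxyethanol, CCOCCO
Why: DDQ benzylic oxidation by hydride abstraction at C4 gives the ring-A-stabilised cation, which the alcohol should trap anti to the 3-OH to set the 4β (3,4-trans) centre.

Step 7
Reactants: 13 (+)-catechin
Product: 14 5,7,3',4'-tetra-O-benzyl-(+)-catechin
Conditions: BnBr (4.2 equiv), K2CO3, DMF, 0 °C → rt
Reagents that add atoms: benzyl bromide, BrCc1ccccc1
Why: Williamson etherification selective for the phenols over the 3-OH, with no stereocentre involved.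

Step 8
Reactants: 12 5,7,3',4'-tetra-O-benzyl-4β-(2-ethoxyethoxy)-(−)-epicatechin; 14 5,7,3',4'-tetra-O-benzyl-(+)-catechin
Product: 15 octa-O-benzyl epicatechin-(4β→8)-catechin, i.e. tetra-O-benzyl-epicatechin-(4β→8)-tetra-O-benzyl-catechin
Conditions: TMSOTf (10 mol %), CH2Cl2, −78 °C; 14 in excess (4 equiv, surplus recovered)
Reagents that add atoms: none
Why: Lewis-acid ionisation of the C4 ether and Friedel–Crafts attack by C8 of 14, its most nucleophilic position, from the face anti to the cis 2-aryl and 3-OH groups should give the 4β→8 bond (3,4-trans).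

Step 9
Reactants: 12 5,7,3',4'-tetra-O-benzyl-4β-(2-ethoxyethoxy)-(−)-epicatechin; 15 octa-O-benzyl epicatechin-(4β→8)-catechin
Product: 16 dodeca-O-benzyl epicatechin-(4β→8)-epicatechin-(4β→8)-catechin
Conditions: TMSOTf (10 mol %), CH2Cl2, −78 °C; 15 in excess (3 equiv, surplus recovered)
Reagents that add atoms: none
Why: the same Friedel–Crafts interflavan coupling, in which the only free C8 of 15 (upper unit) should outcompete the C6 positions and the attack anti to the 3-OH of the cation sets 4β.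

Step 10
Reactants: 9 5,7,3',4'-tetra-O-benzyl-(2R,3R)-2,3-cis-flavan-3,4-diol (C4 epimers); 16 dodeca-O-benzyl epicatechin-(4β→8)-epicatechin-(4β→8)-catechin
Product: 17 hexadeca-O-benzyl epicatechin-(4β→8)-epicatechin-(4β→8)-epicatechin-(4β→8)-catechin
Conditions: Yb(OTf)3 (20 mol %), 4 Å MS, CH2Cl2, 0 °C → rt; 16 in excess (2 equiv, surplus recovered)
Reagents that add atoms: none
Why: Lewis-acid flavan-3,4-diol condensation in which both C4 epimers of 9 ionise to one 2,4,6-trioxybenzyl cation, and C8 of the top unit of 16 should add anti to the cis 2-aryl and 3-OH pair to set the 4β (3,4-trans) centre.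

Step 11
Reactants: 17 hexadeca-O-benzyl epicatechin-(4β→8)-epicatechin-(4β→8)-epicatechin-(4β→8)-catechin
Product: 18 epicatechin-(4β→8)-epicatechin-(4β→8)-epicatechin-(4β→8)-catechin (the target arecatannin tetramer)
Conditions: H2 (1 atm), Pd(OH)2/C, THF/MeOH/H2O, rt
Reagents that add atoms: none
Why: hydrogenolysis of the sixteen aryl benzyl ethers under neutral conditions should leave the interflavan bonds and all stereocentres untouched.

**Compound list**

1 | 3,4-bis(benzyloxy)benzaldehyde | O=Cc1ccc(OCc2ccccc2)c(OCc2ccccc2)c1 | starting material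
2 | ethyl 2-(diphenoxyphosphoryl)acetate | CCOC(=O)CP(=O)(Oc1ccccc1)Oc1ccccc1 | starting material
3 | ethyl (Z)-3-[3,4-bis(benzyloxy)phenyl]prop-2-enoate | CCOC(=O)/C=C\c1ccc(OCc2ccccc2)c(OCc2ccccc2)c1 | intermediate
4 | ethyl (2S,3S)-3-[3,4-bis(benzyloxy)phenyl]oxirane-2-carboxylate (cis) | CCOC(=O)[C@H]1O[C@H]1c1ccc(OCc2ccccc2)c(OCc2ccccc2)c1 | intermediate
5 | (2S,3S)-3-[3,4-bis(benzyloxy)phenyl]oxirane-2-carbaldehyde (cis) | O=C[C@H]1O[C@H]1c1ccc(OCc2ccccc2)c(OCc2ccccc2)c1 | intermediate
6 | 3,5-bis(benzyloxy)phenol | Oc1cc(OCc2ccccc2)cc(OCc2ccccc2)c1 | starting material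
7 | magnesium bis[3,5-bis(benzyloxy)phenoxide] | [Mg+2].[O-]c1cc(OCc2ccccc2)cc(OCc2ccccc2)c1.[O-]c1cc(OCc2ccccc2)cc(OCc2ccccc2)c1 | intermediate
8 | [2,4-bis(benzyloxy)-6-hydroxyphenyl][(2R,3S)-3-[3,4-bis(benzyloxy)phenyl]oxiran-2-yl]methanol (cis-epoxide, carbinol centre unassigned; magnesium salt in the flask) | OC(c1c(O)cc(OCc2ccccc2)cc1OCc1ccccc1)[C@H]1O[C@H]1c1ccc(OCc2ccccc2)c(OCc2ccccc2)c1 | intermediate
9 | 5,7,3',4'-tetra-O-benzyl-(2R,3R)-2,3-cis-flavan-3,4-diol (C4 epimer mixture) | C(c3ccccc3)Oc1cc(OCc3ccccc3)c2c(c1)O[C@H](c1ccc(OCc3ccccc3)c(OCc3ccccc3)c1)[C@H](O)C2O | intermediate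
10 | (−)-epicatechin, (2R,3R) | Oc1cc(O)c2c(c1)O[C@H](c1ccc(O)c(O)c1)[C@H](O)C2 | starting material
11 | 5,7,3',4'-tetra-O-benzyl-(−)-epicatechin | C(c3ccccc3)Oc1cc(OCc3ccccc3)c2c(c1)O[C@H](c1ccc(OCc3ccccc3)c(OCc3ccccc3)c1)[C@H](O)C2 | intermediate
12 | 5,7,3',4'-tetra-O-benzyl-4β-(2-ethoxyethoxy)-(−)-epicatechin (3,4-trans) | C(c3ccccc3)Oc1cc(OCc3ccccc3)c2c(c1)O[C@H](c1ccc(OCc3ccccc3)c(OCc3ccccc3)c1)[C@H](O)[C@H]2OCCOCC | intermediate
13 | (+)-catechin, (2R,3S) | Oc1cc(O)c2c(c1)O[C@H](c1ccc(O)c(O)c1)[C@@H](O)C2 | starting material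
14 | 5,7,3',4'-tetra-O-benzyl-(+)-catechin | C(c3ccccc3)Oc1cc(OCc3ccccc3)c2c(c1)O[C@H](c1ccc(OCc3ccccc3)c(OCc3ccccc3)c1)[C@@H](O)C2 | intermediate
15 | octa-O-benzyl epicatechin-(4β→8)-catechin, all phenols benzylated | C(c3ccccc3)Oc1cc(OCc3ccccc3)c2c(c1)O[C@H](c1ccc(OCc3ccccc3)c(OCc3ccccc3)c1)[C@H](O)[C@H]2c1c(OCc3ccccc3)cc(OCc3ccccc3)c2c1O[C@H](c1ccc(OCc3ccccc3)c(OCc3ccccc3)c1)[C@@H](O)C2 | intermediate
16 | dodeca-O-benzyl epicatechin-(4β→8)-epicatechin-(4β→8)-catechin | C(c3ccccc3)Oc1cc(OCc3ccccc3)c2c(c1)O[C@H](c1ccc(OCc3ccccc3)c(OCc3ccccc3)c1)[C@H](O)[C@H]2c1c(OCc3ccccc3)cc(OCc3ccccc3)c2c1O[C@H](c1ccc(OCc3ccccc3)c(OCc3ccccc3)c1)[C@H](O)[C@H]2c1c(OCc3ccccc3)cc(OCc3ccccc3)c2c1O[C@H](c1ccc(OCc3ccccc3)c(OCc3ccccc3)c1)[C@@H](O)C2 | intermediate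
17 | hexadeca-O-benzyl epicatechin-(4β→8)-epicatechin-(4β→8)-epicatechin-(4β→8)-catechin | C(c3ccccc3)Oc1cc(OCc3ccccc3)c2c(c1)O[C@H](c1ccc(OCc3ccccc3)c(OCc3ccccc3)c1)[C@H](O)[C@H]2c1c(OCc3ccccc3)cc(OCc3ccccc3)c2c1O[C@H](c1ccc(OCc3ccccc3)c(OCc3ccccc3)c1)[C@H](O)[C@H]2c1c(OCc3ccccc3)cc(OCc3ccccc3)c2c1O[C@H](c1ccc(OCc3ccccc3)c(OCc3ccccc3)c1)[C@H](O)[C@H]2c1c(OCc3ccccc3)cc(OCc3ccccc3)c2c1O[C@H](c1ccc(OCc3ccccc3)c(OCc3ccccc3)c1)[C@@H](O)C2 | intermediate
18 | epicatechin-(4β→8)-epicatechin-(4β→8)-epicatechin-(4β→8)-catechin, the target arecatannin tetramer | Oc1cc(O)c2c(c1)O[C@H](c1ccc(O)c(O)c1)[C@H](O)[C@H]2c1c(O)cc(O)c2c1O[C@H](c1ccc(O)c(O)c1)[C@H](O)[C@H]2c1c(O)cc(O)c2c1O[C@H](c1ccc(O)c(O)c1)[C@H](O)[C@H]2c1c(O)cc(O)c2c1O[C@H](c1ccc(O)c(O)c1)[C@@H](O)C2 | target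

**Summary**

Total step count: 11.
Longest linear sequence: 6 steps (steps 1, 2, 3, 4, 10, 11; the branch through steps 5, 6, 8, 9, 10, 11 is equally long).

**Steps most likely to fail**

1. Step 4 (proposed new method). The phenoxide may attack through its para carbon or its oxygen. The new electron-rich benzylic carbinol may ionise and take up a second arene. The epoxide may open 5-exo, open by ionisation with loss of the 2,3-cis relationship, or rearrange under the Lewis acid. Fallback: the top unit is then taken from the chiral pool instead of being built. It sets out from 12 and 16: electrophile 12 is condensed with trimer 16 under the conditions of step 9 (TMSOTf cat., CH2Cl2, −78 °C, 16 in excess), a known interflavan coupling, and the route is rejoined at 17. No new compound is made (F0).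

2. Step 2. With the electron-rich Z-cinnamate the radical intermediate of the manganese epoxidation may rotate before ring closure, leaking to the trans-epoxide and eroding enantioselectivity, and the arene may be chlorinated by hypochlorite. Fallback: setting out from 3, full reduction with i-Bu2AlH (2.2 equiv, CH2Cl2, −78 °C) should give (Z)-3-[3,4-bis(benzyloxy)phenyl]prop-2-en-1-ol F1. Sharpless asymmetric epoxidation (Ti(OiPr)4, D-(−)-diethyl tartrate, t-BuOOH, 4 Å MS, CH2Cl2, −20 °C) should give [(2R,3S)-3-[3,4-bis(benzyloxy)phenyl]oxiran-2-yl]methanol F2. Dess–Martin oxidation (NaHCO3, CH2Cl2) then rejoins the route at 5.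

3. Step 10. The diol-derived cation may be captured by C8 or C6 of a second molecule of 9 (self-condensation) or by C6 of 16, and prolonged acid contact may scramble the existing interflavan bonds. Fallback: a C8 blocking group is used. Setting out from 9, NBS (CH2Cl2, −20 °C) should brominate C8 of ring A to give 8-bromo-5,7,3',4'-tetra-O-benzyl-(2R,3R)-2,3-cis-flavan-3,4-diol F3, which can no longer self-condense at C8. Equimolar coupling of F3 with 16 (Yb(OTf)3, CH2Cl2) should give the 8-bromo-hexadeca-O-benzyl tetramer F4. Hydrogenolysis with added base (H2, Pd(OH)2/C, Et3N, THF/MeOH/H2O) removes the bromine together with the benzyl groups and rejoins the route at 18.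

**Further compounds**

F0 | step 4 | none | none
F1 | step 2 | (Z)-3-[3,4-bis(benzyloxy)phenyl]prop-2-en-1-ol | OC/C=C\c1ccc(OCc2ccccc2)c(OCc2ccccc2)c1
F2 | step 2 | [(2R,3S)-3-[3,4-bis(benzyloxy)phenyl]oxiran-2-yl]methanol (cis) | OC[C@H]1O[C@H]1c1ccc(OCc2ccccc2)c(OCc2ccccc2)c1
F3 | step 10 | 8-bromo-5,7,3',4'-tetra-O-benzyl-(2R,3R)-2,3-cis-flavan-3,4-diol (C4 epimer mixture) | C(c3ccccc3)Oc1cc(OCc3ccccc3)c2c(c1Br)O[C@H](c1ccc(OCc3ccccc3)c(OCc3ccccc3)c1)[C@H](O)C2O
F4 | step 10 | 8-bromo-hexadeca-O-benzyl epicatechin-(4β→8)-epicatechin-(4β→8)-epicatechin-(4β→8)-catechin (bromine at C8 of the top unit) | C(c3ccccc3)Oc1cc(OCc3ccccc3)c2c(c1Br)O[C@H](c1ccc(OCc3ccccc3)c(OCc3ccccc3)c1)[C@H](O)[C@H]2c1c(OCc3ccccc3)cc(OCc3ccccc3)c2c1O[C@H](c1ccc(OCc3ccccc3)c(OCc3ccccc3)c1)[C@H](O)[C@H]2c1c(OCc3ccccc3)cc(OCc3ccccc3)c2c1O[C@H](c1ccc(OCc3ccccc3)c(OCc3ccccc3)c1)[C@H](O)[C@H]2c1c(OCc3ccccc3)cc(OCc3ccccc3)c2c1O[C@H](c1ccc(OCc3ccccc3)c(OCc3ccccc3)c1)[C@@H](O)C2
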